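Late in Monday's run target and starting material sink together, from 32.1% and 36.2% at 25.0 min to 26.5% and 31.7% at 40.0 min, so what matters is what stays put between them.

common to all: free catalyst 0.24 mM

|  | starting material | partner | temperature | remark | time |
|---|---|---|---|---|---|
| Monday's | 0.24 M | 0.36 M | 100 °C | the very flask that is asked about, followed so far |  |
| Sunday's | 0.12 M | 0.36 M | 95 °C | run made earlier |  |
| flask | 0.24 M | 0.360 M | 100 °C |  | 1.0 h |

- Monday's (time / min: target / %, starting material / %): 3.00: 41.2, 55.0; 10.0: 40.9, 43.4; 15.0: 37.6, 40.4; 25.0: 32.1, 36.2; 40.0: 26.5, 31.7
- Sunday's (time / min: target / %, starting material / %): 4.00: 43.7, 52.3; 8.00: 49.1, 41.2; 12.0: 47.2, 37.8; 15.0: 45.8, 35.5; 20.0: 42.8, 33.8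

(readings scatter by 0.3 percentage points)

- noon: at 1.0 h raise the temperature by 15 K, then wait 20 min
- dusk: at 1.0 h take out 90% of the target then present, then wait 20 min
- summer: at 1.0 h add partner, 50.0% of the amount charged, then wait 20 min
- spring: at 1.0 h add free catalyst, 50.0% of the amount charged, then wait 20 min
- winter: change nothing and wait 20 min more

- removed target is counted in
- the earlier runs were read with a standard deviation of 0.3 percentage points
- additions bring no volume worth counting

1. target, in percent of the starting material first charged, at 1.0 h
2. the remedy with the largest gain of target, or "none" below 2 percentage points (noon / dusk / summer / spring / winter / none)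
3. target present, with what was taken out counted in, in percent of the starting material first charged, after dusk
4. target present, with what was taken out counted in, in percent of the starting material first charged, after spring

The coupling quotient (a reaction quotient) is target over starting material times free partner, in concentrations. Free partner is taken as its charge less the starting material that has disappeared, on the assumption that target lost from the flask keeps its partner. Monday's run gives 4.29 /M at 25.0 min and 4.26 /M at 40.0 min; Sunday's last reading gives 4.51 /M. So target over starting material equals the quotient times free partner.

The sum of the two, read over Monday's last interval, halves in 65.0 min. Reckoned here, that sum stands near 47.0% at 1.0 h, and target, following it, near 21.4%, with a split ratio, target over starting material, of 0.774. Dusk banks its share and lets the remainder split again, giving about 31.4%, which is above the 28.5% that summer's split gives, both before further loss.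

The forecast, reading the coupling as “a fast, mildly exothermic equilibrium”, gave 22% at 1.0 h, dusk as best, 29.8% after dusk (lower than the reckoning here) and 15.5% after spring.

The flask gives 21.7%, dusk with a gain of 8.3 percentage points, 30.0% after dusk and 16.1% after spring.

    starting material + partner ⇌ target (K = 4.40 /M, k = 0.0170 /M/s, Ea = 87.0 kJ/mol, ΔH = −16.0 kJ/mol)
    starting material + partner ⇌ isomer of the product (K = 190 /M, k = 4.10 × 10⁻⁴ /M/s, Ea = 100 kJ/mol, ΔH = −39.0 kJ/mol)
    target + free catalyst ⇌ isomer of the product + free catalyst, rate k3*[free catalyst]*[target] forward; the back reaction follows from the equilibrium constant (k = 2.50 /M/s, Ea = 60.0 kJ/mol)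
    2 free catalyst → spent catalyst (k = 1.00 /M/s, Ea = 50.0 kJ/mol)
    (constants at 100 °C)

At 60.0 min the flask's quotient is 4.34 /M. A flask charged with 0.60 M of starting material holds 13.8% target and 17.4% of its partner, yet gives 4.37 /M. The flask asked about has not come to rest at 1.0 h: at 600 min the quotient is 4.41 /M, while target has dropped to 3.76% and isomer of the product has risen from 51.3% to 89.9%. Target over isomer of the product then stands at 0.0418, against 0.0232 at equilibrium.

The numbers in the tables were generated by integration on assumed constants; the scatter is artificial.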